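**Retrosynthetic overview**

1. Number the carbocycle C1 (one prenyl), C2, C3 (two prenyls), C4, C5 (benzoyl), C6. C4, C5, C6 and the benzoyl carbon form a 2-acyl-1,3-dione, carried as a 3-phenylisoxazole-4-carbonyl unit (isoxazole C3 = benzoyl carbon, isoxazole C4 = C5, isoxazole C5 = C6, the 4-carbonyl = C4); the α-carbon of its 5-alkyl group is C1.
2. Target ⇐ primary enaminone (hydrolysis) ⇐ isoxazole-fused hydroxy-enone (reductive N–O cleavage); the heterocycle is opened last.
3. Fused hydroxy-enone ⇐ quaternary β-keto ester by forming C1–C2: the carbanion at the isoxazole 5-CH2 attacks the methyl ester (lateral Dieckmann). This is the only ring closure; the isoxazole ring is purchased.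
4. β-Keto ester ⇐ 5-(4-methylpent-3-enyl)-3-phenylisoxazole-4-carbonyl chloride + lithium enolate of methyl diprenylacetate (C3–C4 bond).
5. Acid chloride ⇐ 5-methyl-3-phenylisoxazole-4-carboxylic acid (lateral prenylation of its dianion); ester ⇐ dimethyl malonate + prenyl bromide (double alkylation, Krapcho reaction).

Key step: step 6

Remark on the chemistry: the target is an achiral, freely tautomerising 2-acylcyclohexane-1,3,5-trione; the drawn dienol and the hydrolysis product of step 8 are the same compound, and no stereocentre has to be set.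

**Route**

Step 1
Reactants: 1 dimethyl malonate; 2 1-bromo-3-methylbut-2-ene (prenyl bromide)
Product: 4 dimethyl 2,2-bis(3-methylbut-2-enyl)propanedioate, via dimethyl 2-(3-methylbut-2-enyl)propanedioate 3 (not isolated)
Conditions: NaH (2.3 equiv), THF–DMF, 0 °C; 2 (2.3 equiv), 0 °C to 50 °C
Reagents that add atoms: none
Why: Double malonate alkylation; the sodium enolate displaces the primary allylic bromide by SN2 twice, and the second alkylation is still easy with this reactive electrophile.

Step 2
Reactants: 4 dimethyl 2,2-bis(3-methylbut-2-enyl)propanedioate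
Product: 5 methyl 5-methyl-2-(3-methylbut-2-enyl)hex-4-enoate (methyl diprenylacetate)
Conditions: LiCl (2 equiv), H2O (2 equiv), DMSO, 160 °C
Reagents that add atoms: none
Why: Krapcho dealkoxycarbonylation; chloride demethylates one ester of the disubstituted malonate, the carboxylate loses CO2 and water protonates the enolate, while the isolated trisubstituted alkenes are inert.

Step 3
Reactants: 6 5-methyl-3-phenylisoxazole-4-carboxylic acid; 2 prenyl bromide
Product: 8 5-(4-methylpent-3-enyl)-3-phenylisoxazole-4-carboxylic acid, via lithium 5-(lithiomethyl)-3-phenylisoxazole-4-carboxylate 7 (not isolated)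
Conditions: n-BuLi (2.1 equiv), THF, −78 °C; 2 (1.05 equiv), −78 to 0 °C; 1 M HCl work-up
Reagents that add atoms: none
Why: Lateral metalation of a 5-methylisoxazole-4-carboxylate; the first equivalent of base forms the carboxylate, the second removes a proton from the 5-methyl group (vinylogous to the carboxylate and held by it), and the dianion is alkylated at its more basic carbon by SN2 on the primary allylic bromide.

Step 4
Reactants: 8 5-(4-methylpent-3-enyl)-3-phenylisoxazole-4-carboxylic acid
Product: 9 5-(4-methylpent-3-enyl)-3-phenylisoxazole-4-carbonyl chloride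
Conditions: (COCl)2 (1.3 equiv), DMF (cat.), CH2Cl2, 0 °C to rt; concentrate, strip with toluene, use crude
Reagents that add atoms: oxalyl chloride, O=C(Cl)C(=O)Cl
Why: Acid chloride formation through the chloroiminium catalyst (the parent 5-methyl acid chloride is a standard acylating agent); HCl leaves with CO and CO2, and hydrochlorination of the remote trisubstituted alkene should be slow in cold CH2Cl2.

Step 5
Reactants: 5 methyl 5-methyl-2-(3-methylbut-2-enyl)hex-4-enoate; 9 5-(4-methylpent-3-enyl)-3-phenylisoxazole-4-carbonyl chloride
Product: 11 methyl 2,2-bis(3-methylbut-2-enyl)-3-[5-(4-methylpent-3-enyl)-3-phenylisoxazol-4-yl]-3-oxopropanoate, via lithium enolate of methyl 5-methyl-2-(3-methylbut-2-enyl)hex-4-enoate 10 (not isolated)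
Conditions: LiN(iPr)2 (1.05 equiv), THF, −78 °C; cannulate into 9 (1.0 equiv) in THF, −78 °C; AcOH quench at −78 °C
Reagents that add atoms: none
Why: Crossed Claisen-type C-acylation of a fully substituted lithium ester enolate by an aroyl chloride; the product has a quaternary α-carbon and cannot quench the enolate there, and inverse addition with a cold quench keeps the enolate from acting as a base on the isoxazole 5-CH2.

Step 6
Reactants: 11 methyl 2,2-bis(3-methylbut-2-enyl)-3-[5-(4-methylpent-3-enyl)-3-phenylisoxazol-4-yl]-3-oxopropanoate
Product: 13 6-hydroxy-5,5,7-tris(3-methylbut-2-enyl)-3-phenyl-1,2-benzoxazol-4(5H)-one, via lithium dienolate of the keto ester 12 (not isolated)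
Conditions: LiN(SiMe3)2 (2.5 equiv), THF, −78 °C, slow addition of 11; warm to 0 °C; 1 M HCl work-up
Reagents that add atoms: none
Why: LiN(SiMe3)2 removes a proton from the isoxazole 5-CH2 (ring C1), a vinylogous α-position of the 4-acyl ketone, to give dienolate 12, whose carbon terminus adds to the methyl ester carbonyl (ring C2) on the quaternary carbon and expels methoxide, forming C1–C2. The closest known reaction types are the lateral metalation–acylation of 5-alkylisoxazole-4-carbonyl compounds and the intramolecular Claisen (Dieckmann) closure of toluate-type benzylic anions. The one ring formed is the six-membered carbocycle, closed in the stereoelectronically allowed 6-(enolendo)-exo-trig mode; no stereocentre is created. The step needs deprotonation in preference to carbonyl addition or reduction, and C- in preference to O-acylation: the lateral CH2 is the only acidic C–H in 11, the hindered silylamide has no β-hydrogen to transfer to the non-enolisable ketone, and the isoxazole ties the C6 oxygen to nitrogen and leaves C5 without a hydrogen, so neither a pyranone-forming O-attack nor a competing enolate is available. The acidic product is deprotonated by the second equivalent of base, which makes the condensation irreversible and protects the new carbonyl; slow addition of 11 to excess base keeps the liberated LiOMe from cleaving unreacted 11 by retro-Claisen attack.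

Step 7
Reactants: 13 6-hydroxy-5,5,7-tris(3-methylbut-2-enyl)-3-phenyl-1,2-benzoxazol-4(5H)-one
Product: 14 2-[amino(phenyl)methylidene]-5-hydroxy-4,6,6-tris(3-methylbut-2-enyl)cyclohex-4-ene-1,3-dione
Conditions: Mo(CO)6 (1.0 equiv), MeCN–H2O (10:1), 80 °C, argon
Reagents that add atoms: none
Why: Reductive N–O cleavage of an isoxazole by zerovalent molybdenum; the metal binds nitrogen and inserts into the weak N–O bond, and water supplies the two hydrogens to give the vinylogous amide, while the alkenes, ketone and enol are untouched because no hydride or hydrogen gas is present.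

Step 8
Reactants: 14 2-[amino(phenyl)methylidene]-5-hydroxy-4,6,6-tris(3-methylbut-2-enyl)cyclohex-4-ene-1,3-dione
Product: 15 2-benzoyl-3,5-dihydroxy-4,4,6-tris(3-methylbut-2-enyl)cyclohexa-2,5-dien-1-one (CNP0210463.0)
Conditions: 2 M aq. HCl–THF (1:3), degassed, 45 °C, argon
Reagents that add atoms: water, O
Why: Acid hydrolysis of a primary vinylogous amide; protonation gives an iminium ion, water adds to the amino-bearing carbon and ammonia leaves as ammonium to give the chelated β-triketone, and dilute acid at mild temperature under argon should stay below the threshold for cyclisation of prenyl groups onto the enol oxygens and prevent autoxidation.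

**Compound list**

1 | dimethyl malonate | COC(=O)CC(=O)OC | starting material
2 | 1-bromo-3-methylbut-2-ene (prenyl bromide) | CC(C)=CCBr | starting material
3 | dimethyl 2-(3-methylbut-2-enyl)propanedioate | COC(=O)C(CC=C(C)C)C(=O)OC | intermediate (not isolated)
4 | dimethyl 2,2-bis(3-methylbut-2-enyl)propanedioate | COC(=O)C(CC=C(C)C)(CC=C(C)C)C(=O)OC | intermediate
5 | methyl 5-methyl-2-(3-methylbut-2-enyl)hex-4-enoate | COC(=O)C(CC=C(C)C)CC=C(C)C | intermediate
6 | 5-methyl-3-phenylisoxazole-4-carboxylic acid | Cc1onc(-c2ccccc2)c1C(=O)O | starting material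
7 | lithium 5-(lithiomethyl)-3-phenylisoxazole-4-carboxylate (dianion of 6) | [Li]Cc1onc(-c2ccccc2)c1C(=O)O[Li] | intermediate (not isolated)
8 | 5-(4-methylpent-3-enyl)-3-phenylisoxazole-4-carboxylic acid | CC(C)=CCCc1onc(-c2ccccc2)c1C(=O)O | intermediate
9 | 5-(4-methylpent-3-enyl)-3-phenylisoxazole-4-carbonyl chloride | CC(C)=CCCc1onc(-c2ccccc2)c1C(Cl)=O | intermediate
10 | lithium enolate of methyl 5-methyl-2-(3-methylbut-2-enyl)hex-4-enoate | COC(O[Li])=C(CC=C(C)C)CC=C(C)C | intermediate (not isolated)
11 | methyl 2,2-bis(3-methylbut-2-enyl)-3-[5-(4-methylpent-3-enyl)-3-phenylisoxazol-4-yl]-3-oxopropanoate | COC(=O)C(CC=C(C)C)(CC=C(C)C)C(=O)c1c(-c2ccccc2)noc1CCC=C(C)C | intermediate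
12 | lithium dienolate of 11 (O-lithio enolate of the ketone, conjugated through the isoxazole C4–C5 bond to the deprotonated 5-CH) | COC(=O)C(CC=C(C)C)(CC=C(C)C)C(O[Li])=C1C(c2ccccc2)=NOC1=CCC=C(C)C | intermediate (not isolated)
13 | 6-hydroxy-5,5,7-tris(3-methylbut-2-enyl)-3-phenyl-1,2-benzoxazol-4(5H)-one (drawn as the 6-enol) | O=C1c2c(-c3ccccc3)noc2C(CC=C(C)C)=C(O)C1(CC=C(C)C)CC=C(C)C | intermediate
14 | 2-[amino(phenyl)methylidene]-5-hydroxy-4,6,6-tris(3-methylbut-2-enyl)cyclohex-4-ene-1,3-dione (one tautomer; exocyclic C=C geometry not fixed) | NC(c1ccccc1)=C1C(=O)C(CC=C(C)C)=C(O)C(CC=C(C)C)(CC=C(C)C)C1=O | intermediate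
15 | 2-benzoyl-3,5-dihydroxy-4,4,6-tris(3-methylbut-2-enyl)cyclohexa-2,5-dien-1-one | CC(C)=CCC1=C(O)C(CC=C(C)C)(CC=C(C)C)C(O)=C(C(=O)c2ccccc2)C1=O | target

**Step count**

Total steps: 8. Longest linear sequence: 6 steps (steps 3, 4, 5, 6, 7, 8 from 6; equally steps 1, 2, 5, 6, 7, 8 from 1).

**Steps most likely to fail**

Step 6. The secondary lateral carbanion may form only in low equilibrium concentration and add slowly to the ester on the quaternary carbon, so that methoxide-induced retro-Claisen cleavage of the non-enolisable β-keto ester overtakes ring closure. The fallback closes the same C1–C2 bond with an unhindered primary lateral anion and brings in the third prenyl group afterwards. It sets out from 6, which oxalyl chloride and catalytic DMF convert into 5-methyl-3-phenylisoxazole-4-carbonyl chloride F1. Acylation of enolate 10 (from 5, as in step 5) with F1 should give methyl 2,2-bis(3-methylbut-2-enyl)-3-(5-methyl-3-phenylisoxazol-4-yl)-3-oxopropanoate F2. LiN(SiMe3)2 in THF then closes the ring to 6-hydroxy-5,5-bis(3-methylbut-2-enyl)-3-phenyl-1,2-benzoxazol-4(5H)-one F3. The lithium enolate of F3, a heteroaryl-conjugated ketone enolate comparable to a 2-tetralone enolate, is alkylated on carbon C7 with one equivalent of 2 in THF at 0 °C, and the route is rejoined at 13.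

Step 5. The hindered, fully substituted enolate may acylate slowly or on oxygen, or may instead deprotonate the isoxazole 5-CH2 of the acid chloride or of the product, giving oligomers and premature cyclisation. The fallback builds the quaternary carbon by alkylation instead of acylation and sets out from 9. Acylation of potassium methyl malonate with 9 (MgCl2, Et3N, MeCN) gives 2-(methoxycarbonyl)-3-[5-(4-methylpent-3-enyl)-3-phenylisoxazol-4-yl]-3-oxopropanoic acid F4, which is not isolated and loses CO2 on acidic work-up to give methyl 3-[5-(4-methylpent-3-enyl)-3-phenylisoxazol-4-yl]-3-oxopropanoate F5. Double C-alkylation of F5 with 2 (K2CO3, acetone, reflux) passes through methyl 2-(3-methylbut-2-enyl)-3-[5-(4-methylpent-3-enyl)-3-phenylisoxazol-4-yl]-3-oxopropanoate F6 and rejoins the route at 11. The carbonate base is too weak to touch the lateral CH2, and steps 1 and 2 become unnecessary.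

Step 3. Butyllithium may add to the isoxazole C=N bond or fragment the ring, the second deprotonation may be incomplete, or the lateral carbon may be alkylated twice. The fallback assembles the isoxazole with the side chain already in place and sets out from 2. Alkylation of the dianion of methyl acetoacetate (NaH, then n-BuLi, THF, 0 °C) with 2 at the terminal carbon gives methyl 7-methyl-3-oxooct-6-enoate F7. Condensation of the sodium enolate of F7 with N-hydroxybenzenecarboximidoyl chloride (NaOMe, MeOH, 0 °C to rt), by C-imidoylation and cyclodehydration, gives methyl 5-(4-methylpent-3-enyl)-3-phenylisoxazole-4-carboxylate F8. Saponification with LiOH in THF–H2O returns the route at 8.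

**Further compounds**

F1 | step 6 | 5-methyl-3-phenylisoxazole-4-carbonyl chloride | Cc1onc(-c2ccccc2)c1C(Cl)=O
F2 | step 6 | methyl 2,2-bis(3-methylbut-2-enyl)-3-(5-methyl-3-phenylisoxazol-4-yl)-3-oxopropanoate | COC(=O)C(CC=C(C)C)(CC=C(C)C)C(=O)c1c(-c2ccccc2)noc1C
F3 | step 6 | 6-hydroxy-5,5-bis(3-methylbut-2-enyl)-3-phenyl-1,2-benzoxazol-4(5H)-one | O=C1c2c(-c3ccccc3)noc2C=C(O)C1(CC=C(C)C)CC=C(C)C
F4 | step 5 | 2-(methoxycarbonyl)-3-[5-(4-methylpent-3-enyl)-3-phenylisoxazol-4-yl]-3-oxopropanoic acid | COC(=O)C(C(=O)O)C(=O)c1c(-c2ccccc2)noc1CCC=C(C)C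
F5 | step 5 | methyl 3-[5-(4-methylpent-3-enyl)-3-phenylisoxazol-4-yl]-3-oxopropanoate | COC(=O)CC(=O)c1c(-c2ccccc2)noc1CCC=C(C)C
F6 | step 5 | methyl 2-(3-methylbut-2-enyl)-3-[5-(4-methylpent-3-enyl)-3-phenylisoxazol-4-yl]-3-oxopropanoate | COC(=O)C(CC=C(C)C)C(=O)c1c(-c2ccccc2)noc1CCC=C(C)C
F7 | step 3 | methyl 7-methyl-3-oxooct-6-enoate | COC(=O)CC(=O)CCC=C(C)C
F8 | step 3 | methyl 5-(4-methylpent-3-enyl)-3-phenylisoxazole-4-carboxylate | COC(=O)c1c(-c2ccccc2)noc1CCC=C(C)C
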